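I decide to stop watching the clock for amber and teal and to count partner instead, since in gamma and eta the starting material stands still well before the asked time.

common to all: starting material 23 mM
- gamma: partner 0.72 equiv; run made earlier
- eta: partner 1.1 equiv; run made earlier
- alpha: partner 2.5 equiv; run made earlier
- amber: partner 0.600 equiv; time 25 h
- teal: partner 1.20 equiv; time 25 h
- grey: partner 2.40 equiv; time 25 h

| run | time / h | target / % | starting material / % | intermediate A / % | side product / % | intermediate B / % |
|---|---|---|---|---|---|---|
| gamma | 4.00 | 0.7 | 65.6 | 20.1 | 0.5 | 8.5 |
| gamma | 8.00 | 3.1 | 61.5 | 18.1 | 1.7 | 11.8 |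
| gamma | 10.0 | 5.5 | 62.2 | 16.4 | 4.3 | 10.4 |
| gamma | 15.0 | 6.6 | 60.6 | 12.5 | 3.7 | 10.4 |
| gamma | 20.0 | 8.9 | 63.5 | 10.6 | 4.2 | 8.5 |
| eta | 4.00 | 1.3 | 52.7 | 22.9 | 5.9 | 15.3 |
| eta | 8.00 | 8.4 | 47.8 | 18.5 | 7.3 | 18.3 |
| eta | 10.0 | 9.7 | 45.4 | 16.9 | 6.5 | 19.9 |
| eta | 15.0 | 14.0 | 45.0 | 12.0 | 5.6 | 15.3 |
| eta | 20.0 | 19.9 | 43.6 | 10.4 | 7.3 | 14.2 |
| alpha | 1.50 | 0.5 | 39.1 | 26.0 | 6.0 | 21.1 |
| alpha | 4.00 | 5.9 | 18.5 | 17.0 | 9.9 | 39.0 |
| alpha | 8.00 | 17.1 | 10.4 | 7.6 | 15.3 | 42.8 |
| alpha | 12.0 | 25.6 | 6.4 | 4.1 | 18.7 | 37.1 |
| alpha | 20.0 | 42.5 | 2.9 | 2.7 | 15.8 | 28.7 |

(readings scatter by 1 percentage point)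

* which of these there is most of at the end, counted by the starting material in it, amber (side product / intermediate B / intermediate A / starting material / target)
* which of these there is most of at the end, counted by the starting material in it, teal (side product / intermediate B / intermediate A / starting material / target)
* which of these there is most of at the end, counted by the starting material in it, grey (side product / intermediate B / intermediate A / starting material / target)
* how much there is at the end of the one of these that leads, in percent of the starting material charged: amber
* how much there is at the end of the one of these that leads, in percent of the starting material charged: teal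
* how much there is at the end of the one of these that leads, in percent of the starting material charged: grey

- the numbers in the tables scatter by 1 percentage point (one standard deviation)

1. I freeze the stall. From 10.0 h to 20.0 h, [starting material] averages 62.1 % in gamma and 44.7 % in eta, with no trend that I can tell from a scatter of 1 percentage point, so I take these means as the levels that hold at the end.

2. I divide the equivalents of partner charged by the fraction of starting material consumed at the stall, which gives 1.90 for gamma and 1.99 for eta, and I carry their mean, 1.94, as the partner price.

3. Reckoned from the full charge, the price puts amber at 69.1 % and teal at 38.3 %, but this is the weak link, because a single line from the full charge cannot pass through both stalls when gamma and eta read different prices.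

4. I reforge it by stepping from the nearest run and pricing just the difference in charge, which gives 68.3 % for amber from gamma and 39.5 % for teal from eta. In teal I expect starting material to lead, since the target in eta at 20.0 h is 19.9 %, less than that level, and amber, with less partner, should lead the same way.

5. Grey carries more partner than the price, so I expect no stall and follow alpha instead, whose last readings give intermediate B a first-order loss of 0.0642 h⁻¹. Taking grey for alpha and running this on from the last reading of alpha to the asked time, I reckon the target in grey at 50.4 %, ahead of the 20.8 % I reckon for intermediate B.

The forecast names starting material at 69 % for amber, starting material at 41 % for teal and target at 49 % for grey, holding that “each starting material consumes about 2 partners”, and so it names the same leaders as I do, with amounts that differ from my 68.3 %, 39.5 % and 50.4 %.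

The flask gives starting material at 68.4 % in amber, starting material at 40.7 % in teal and target at 49.4 % in grey.

    starting material + partner ⇌ intermediate A (K = 94.0 L mol⁻¹, k = 15.0 L mol⁻¹ h⁻¹)
    partner + intermediate A → intermediate B (k = 14.8 L mol⁻¹ h⁻¹)
    partner + intermediate A → side product (k = 3.64 L mol⁻¹ h⁻¹)
    partner + intermediate A ⇌ intermediate C (K = 52.0 L mol⁻¹, k = 3.66 L mol⁻¹ h⁻¹)
    intermediate B → target (k = 0.0622 h⁻¹)

At the end of teal, partner stands at 8.5 % of its own charge, less than the 41 % of starting material; teal is charged below the price, which makes partner the limiting reagent there, and the result of teal puts the price at 2.02. The neighbouring flask is teal read at 4.0 d: the price, which holds no clock, again gives 39.5 %, and that flask holds 40.2 % of starting material, while target now leads at 44.6 %.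

(The data come from a simulation from invented constants; the scatter is artificial.)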